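The cycloheptenone is cut at C7, the lone methylene between the C1 carbonyl and C6 of the seven-membered ring: removing it leaves a 4,4,5-trisubstituted cyclohex-2-enone whose C6 carries bromomethyl and allyl (latent acetonyl). One radical chain moves that carbon in beside the carbonyl, enlarges the ring from six to seven members and creates C6 by hydrogen transfer anti to the C5 arm. The precursor's C4/C5 pair comes from an enantioselective Diels–Alder reaction of an E-enynal, which fixes methyl and arm cis by alkene geometry; the arm is a silylalkyne, later converted into the Z-enol senecioate by ruthenium-catalysed acid addition.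

Key step: step 10

Numbering: ring atoms keep the target's numbers in every compound (C1 carbonyl or enol carbon, C2=C3, C4 quaternary, C5 with the two-carbon arm, C6 with the three-carbon arm, C7 the inserted methylene); descriptors in the names refer to these numbers.

Assumption: the cationic oxazaborolidine is taken to bind the 2-methyl-2-enal as is usual for 2-substituted enals (formyl C–H···O contact, s-trans enal, diene entering on the face remote from the shielding aryl group), which calls for the (R)-configured catalyst.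

Precursor design: in 19 the acetonyl arm is carried as allyl and the C5 arm as a triisopropylsilyl alkyne. Both are inert to enolates and tin radicals, neither puts an activated C–H within 1,5-reach of the C7 radical, no ketal or silyl ether has to be handled around the key step, and the alkyne leads directly to the Z-enol ester.

Step 1
Reactants: 1 3-(triisopropylsilyl)prop-2-ynal; 2 2-(triphenylphosphoranylidene)propanal
Product: 3 (E)-2-methyl-5-(triisopropylsilyl)pent-2-en-4-ynal
Conditions: CH2Cl2, rt
Reagents that add atoms: none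
Why: Wittig olefination with a stabilised formyl ylide, which attacks only the more electrophilic ynal and should give the E-enal (formyl trans to alkynyl), the geometry that later places methyl and alkynyl cis on the ring.

Step 2
Reactants: 4 but-3-en-2-one
Product: 5 2-(triisopropylsilyloxy)buta-1,3-diene
Conditions: iPr3SiOTf, Et3N, Et2O, 0 °C to rt
Reagents that add atoms: triisopropylsilyl trifluoromethanesulfonate, CC(C)[Si](OS(=O)(=O)C(F)(F)F)(C(C)C)C(C)C
Why: Soft enolisation and O-silylation of the enone give the 2-silyloxydiene, and the bulky silyl group keeps the derived enol ether intact through the next three steps.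

Step 3
Reactants: 3 (E)-2-methyl-5-(triisopropylsilyl)pent-2-en-4-ynal; 5 2-(triisopropylsilyloxy)buta-1,3-diene
Product: 6 (4S,5S)-4-methyl-1-(triisopropylsilyloxy)-5-[(triisopropylsilyl)ethynyl]cyclohex-1-ene-4-carbaldehyde (CH3 and alkynyl cis)
Conditions: (R)-1-(2-methylphenyl)-3,3-diphenyltetrahydro-1H,3H-pyrrolo[1,2-c][1,3,2]oxazaborole (20 mol %), Tf2NH (17 mol %), CH2Cl2, −78 to −20 °C
Reagents that add atoms: none
Why: Catalytic enantioselective Diels–Alder reaction under chiral cationic oxazaborolidine activation; the nucleophilic CH2 terminus of the siloxydiene bonds to the β-carbon of the enal ("para" orientation), suprafacial addition to the E-alkene fixes CH3 and alkynyl cis at C4/C5, and the catalyst, by shielding one face of the s-trans enal, sets the absolute configuration of both centres together.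

Step 4
Reactants: 6 (4S,5S)-4-methyl-1-(triisopropylsilyloxy)-5-[(triisopropylsilyl)ethynyl]cyclohex-1-ene-4-carbaldehyde; 7 methyltriphenylphosphonium bromide
Product: 8 (4R,5S)-4-ethenyl-4-methyl-1-(triisopropylsilyloxy)-5-[(triisopropylsilyl)ethynyl]cyclohex-1-ene
Conditions: 7, KN(SiMe3)2, THF, 0 °C; then 6, 0 °C to rt
Reagents that add atoms: none
Why: Wittig methylenation of a non-enolisable neopentyl aldehyde, which leaves the silyl enol ether and the silylalkyne untouched and affects no stereocentre (the descriptor at C4 changes only through priorities).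

Step 5
Reactants: 8 (4R,5S)-4-ethenyl-4-methyl-1-(triisopropylsilyloxy)-5-[(triisopropylsilyl)ethynyl]cyclohex-1-ene; 9 1-bromo-2-methylprop-1-ene
Product: 11 (4S,5S)-4-methyl-4-(4-methylpent-3-en-1-yl)-1-(triisopropylsilyloxy)-5-[(triisopropylsilyl)ethynyl]cyclohex-1-ene, via B-alkyl-9-BBN adduct 10 (not isolated)
Conditions: 9-BBN, THF, rt; then 9, [1,1'-bis(diphenylphosphino)ferrocene]PdCl2 (5 mol %), K3PO4 (aq), DMF, 50 °C
Reagents that add atoms: none
Why: Anti-Markovnikov hydroboration of the only monosubstituted alkene with 9-BBN followed by B-alkyl Suzuki–Miyaura coupling with the alkenyl bromide completes the 4-methylpent-3-enyl chain, the trisubstituted enol ether and the hindered silylalkyne being far slower towards 9-BBN.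

Step 6
Reactants: 11 (4S,5S)-4-methyl-4-(4-methylpent-3-en-1-yl)-1-(triisopropylsilyloxy)-5-[(triisopropylsilyl)ethynyl]cyclohex-1-ene
Product: 12 (4S,5S)-4-methyl-4-(4-methylpent-3-en-1-yl)-5-[(triisopropylsilyl)ethynyl]cyclohex-2-en-1-one
Conditions: Pd(OAc)2 (1.1 equiv), DMSO, 40 °C
Reagents that add atoms: none
Why: Saegusa–Ito oxidation; palladation of the enol ether at C2 and β-hydride elimination from C3 should give the C2=C3 enone without regiochemical ambiguity, because the cycloaddition laid the enol ether down on that side.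

Step 7
Reactants: 12 (4S,5S)-4-methyl-4-(4-methylpent-3-en-1-yl)-5-[(triisopropylsilyl)ethynyl]cyclohex-2-en-1-one; 13 allyl bromide
Product: 15 (4S,5S,6S)-4-methyl-4-(4-methylpent-3-en-1-yl)-6-(prop-2-en-1-yl)-5-[(triisopropylsilyl)ethynyl]cyclohex-2-en-1-one (allyl trans to alkynyl expected; the C6 epimer is equally usable), via lithium dienolate 14 (not isolated)
Conditions: LiN(iPr)2, THF, −78 °C; then 13, −78 to −20 °C
Reagents that add atoms: none
Why: Kinetic α'-deprotonation of the enone (C4 is quaternary, so no γ-proton competes) and enolate alkylation with a reactive allylic halide; allyl is the acetonyl skeleton in masked form and the configuration created at C6 is of no consequence.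

Step 8
Reactants: 15 (4S,5S,6S)-4-methyl-4-(4-methylpent-3-en-1-yl)-6-(prop-2-en-1-yl)-5-[(triisopropylsilyl)ethynyl]cyclohex-2-en-1-one; 16 formaldehyde (monomer from cracked paraformaldehyde)
Product: 18 (4S,5R,6R)-6-(hydroxymethyl)-4-methyl-4-(4-methylpent-3-en-1-yl)-6-(prop-2-en-1-yl)-5-[(triisopropylsilyl)ethynyl]cyclohex-2-en-1-one (C6 epimer equally usable), via lithium dienolate 17 (not isolated)
Conditions: LiN(iPr)2, THF, −78 to −40 °C; CH2O (gas), −78 °C; aq NH4Cl
Reagents that add atoms: none
Why: Aldol addition of the tetrasubstituted lithium enolate to monomeric formaldehyde, the smallest electrophile, builds the quaternary C6; either configuration there serves because the centre later becomes a radical.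

Step 9
Reactants: 18 (4S,5R,6R)-6-(hydroxymethyl)-4-methyl-4-(4-methylpent-3-en-1-yl)-6-(prop-2-en-1-yl)-5-[(triisopropylsilyl)ethynyl]cyclohex-2-en-1-one
Product: 19 (4S,5S,6S)-6-(bromomethyl)-4-methyl-4-(4-methylpent-3-en-1-yl)-6-(prop-2-en-1-yl)-5-[(triisopropylsilyl)ethynyl]cyclohex-2-en-1-one (key-step precursor; C6 epimer equally usable)
Conditions: CBr4, PPh3, CH2Cl2, 0 to 40 °C
Reagents that add atoms: carbon tetrabromide, BrC(Br)(Br)Br
Why: Appel bromination under neutral conditions turns the neopentyl-type primary alcohol into the bromide without a carbocation (no rearrangement) and without base (no retro-aldol loss of formaldehyde).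

Step 10
Reactants: 19 (4S,5S,6S)-6-(bromomethyl)-4-methyl-4-(4-methylpent-3-en-1-yl)-6-(prop-2-en-1-yl)-5-[(triisopropylsilyl)ethynyl]cyclohex-2-en-1-one
Product: 20 (4S,5S,6S)-4-methyl-4-(4-methylpent-3-en-1-yl)-6-(prop-2-en-1-yl)-5-[(triisopropylsilyl)ethynyl]cyclohept-2-en-1-one
Conditions: Bu3SnH (1.3 equiv, syringe pump over 8 h), AIBN (0.2 equiv), benzene (5 mM), 80 °C
Reagents that add atoms: none
Why: Bu3Sn• abstracts bromine from 19; the primary radical on the future C7 adds to the C1 carbonyl carbon, and the resulting cyclopropyloxy radical reopens by breaking the old C1–C6 bond, so that C7 ends between C1 and C6 and the radical moves to the tertiary C6, where Bu3SnH delivers hydrogen and regenerates Bu3Sn•. This is the Dowd–Beckwith one-carbon ring expansion of an α-halomethyl cyclic ketone (radical 1,2-acyl shift), here driven by the primary-to-tertiary radical gain in place of the usual ester stabilisation. The seven-membered ring is not closed directly: a 3-exo-trig addition to C=O makes a bicyclo[4.1.0] oxy radical whose internal bond then fragments (ring enlargement from six to seven). C6 is the only new stereocentre; it is set in the final hydrogen transfer, which should occur on the face of the planar C6 radical opposite to the C5 alkynyl arm (whose triisopropylsilyl cap overhangs that face) and to the cis C4 methyl group, leaving allyl cis to the arm. The step needs the acyl shift to outrun direct reduction of the primary radical, which the millimolar stationary tin hydride concentration and 80 °C should secure, and it needs the radical to find no easier exit: in 19 C4 is quaternary, no alkene lies within 5-exo reach of C7 and no C–H bond next to oxygen lies within 1,5-reach. The configuration of C6 in 19 is erased, so either epimer of 19 converges on 20.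

Step 11
Reactants: 20 (4S,5S,6S)-4-methyl-4-(4-methylpent-3-en-1-yl)-6-(prop-2-en-1-yl)-5-[(triisopropylsilyl)ethynyl]cyclohept-2-en-1-one
Product: 21 (4S,5S,6S)-4-methyl-4-(4-methylpent-3-en-1-yl)-6-(2-oxopropyl)-5-[(triisopropylsilyl)ethynyl]cyclohept-2-en-1-one
Conditions: PdCl2 (20 mol %), CuCl (1 equiv), O2 (1 atm), DMF/H2O 7:1, rt
Reagents that add atoms: water, O
Why: Tsuji–Wacker oxidation is selective for the monosubstituted terminal alkene (Markovnikov hydroxypalladation), so the trisubstituted alkene, the enone and the hindered silylalkyne should remain untouched while the acetonyl arm is unveiled.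

Step 12
Reactants: 21 (4S,5S,6S)-4-methyl-4-(4-methylpent-3-en-1-yl)-6-(2-oxopropyl)-5-[(triisopropylsilyl)ethynyl]cyclohept-2-en-1-one
Product: 22 (4R,5S,6S)-2-iodo-4-methyl-4-(4-methylpent-3-en-1-yl)-6-(2-oxopropyl)-5-[(triisopropylsilyl)ethynyl]cyclohept-2-en-1-one
Conditions: I2, pyridine, CH2Cl2, 0 °C to rt
Reagents that add atoms: iodine, II
Why: Pyridine-mediated α-iodination of the enone (conjugate addition of pyridine, iodination of the enolate, elimination), a sequence known to work for enones with a quaternary γ-carbon; the saturated methyl ketone is not enolised under these conditions and no stereocentre is touched.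

Step 13
Reactants: 22 (4R,5S,6S)-2-iodo-4-methyl-4-(4-methylpent-3-en-1-yl)-6-(2-oxopropyl)-5-[(triisopropylsilyl)ethynyl]cyclohept-2-en-1-one; 23 (tributylstannyl)methanol
Product: 24 (4S,5S,6S)-2-(hydroxymethyl)-4-methyl-4-(4-methylpent-3-en-1-yl)-6-(2-oxopropyl)-5-[(triisopropylsilyl)ethynyl]cyclohept-2-en-1-one
Conditions: Pd(PPh3)4 (10 mol %), 1,4-dioxane, 90 °C
Reagents that add atoms: none
Why: Stille coupling of the α-iodoenone with the hydroxymethylstannane transfers CH2OH to C2 under neutral conditions that tolerate both ketones, the trisubstituted alkene and the silylalkyne.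

Step 14
Reactants: 24 (4S,5S,6S)-2-(hydroxymethyl)-4-methyl-4-(4-methylpent-3-en-1-yl)-6-(2-oxopropyl)-5-[(triisopropylsilyl)ethynyl]cyclohept-2-en-1-one
Product: 25 (4S,5R,6S)-5-ethynyl-2-(hydroxymethyl)-4-methyl-4-(4-methylpent-3-en-1-yl)-6-(2-oxopropyl)cyclohept-2-en-1-one
Conditions: Bu4NF, THF (wet), 0 °C
Reagents that add atoms: none
Why: Fluoride-induced protodesilylation of the alkynylsilane at low temperature and short contact time; the silyl cap is removed only now because a free terminal alkyne would not survive the radical, Wacker and coupling steps.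

Step 15
Reactants: 25 (4S,5R,6S)-5-ethynyl-2-(hydroxymethyl)-4-methyl-4-(4-methylpent-3-en-1-yl)-6-(2-oxopropyl)cyclohept-2-en-1-one; 26 3-methylbut-2-enoic acid
Product: 27 (Z)-2-[(4R,5R,6S)-2-(hydroxymethyl)-4-methyl-4-(4-methylpent-3-en-1-yl)-1-oxo-6-(2-oxopropyl)cyclohept-2-en-5-yl]ethenyl 3-methylbut-2-enoate (target)
Conditions: Ru(η3-CH2C(CH3)CH2)2[Ph2P(CH2)4PPh2] (5 mol %), toluene, 60 °C
Reagents that add atoms: none
Why: Ruthenium-catalysed anti-Markovnikov addition of a carboxylic acid to a terminal alkyne through a ruthenium vinylidene, which puts oxygen on the terminal carbon and should give the Z-enol ester; the ketones, the trisubstituted alkene and the free alcohol are spectators under these neutral conditions.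

Compound list
1 | 3-(triisopropylsilyl)prop-2-ynal | O=CC#C[Si](C(C)C)(C(C)C)C(C)C | starting material
2 | 2-(triphenylphosphoranylidene)propanal | CC(C=O)=P(c1ccccc1)(c1ccccc1)c1ccccc1 | starting material
3 | (E)-2-methyl-5-(triisopropylsilyl)pent-2-en-4-ynal | O=C/C(C)=C/C#C[Si](C(C)C)(C(C)C)C(C)C | intermediate
4 | but-3-en-2-one | CC(=O)C=C | starting material
5 | 2-(triisopropylsilyloxy)buta-1,3-diene | C=CC(=C)O[Si](C(C)C)(C(C)C)C(C)C | intermediate
6 | (4S,5S)-4-methyl-1-(triisopropylsilyloxy)-5-[(triisopropylsilyl)ethynyl]cyclohex-1-ene-4-carbaldehyde | C1C(O[Si](C(C)C)(C(C)C)C(C)C)=CC[C@](C)(C=O)[C@H]1C#C[Si](C(C)C)(C(C)C)C(C)C | intermediate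
7 | methyltriphenylphosphonium bromide | C[P+](c1ccccc1)(c1ccccc1)c1ccccc1.[Br-] | starting material
8 | (4R,5S)-4-ethenyl-4-methyl-1-(triisopropylsilyloxy)-5-[(triisopropylsilyl)ethynyl]cyclohex-1-ene | C1C(O[Si](C(C)C)(C(C)C)C(C)C)=CC[C@](C)(C=C)[C@H]1C#C[Si](C(C)C)(C(C)C)C(C)C | intermediate
9 | 1-bromo-2-methylprop-1-ene | CC(C)=CBr | starting material
10 | 9-{2-[(4S,5S)-4-methyl-1-(triisopropylsilyloxy)-5-[(triisopropylsilyl)ethynyl]cyclohex-1-en-4-yl]ethyl}-9-borabicyclo[3.3.1]nonane | C1C(O[Si](C(C)C)(C(C)C)C(C)C)=CC[C@](C)(CCB2C3CCCC2CCC3)[C@H]1C#C[Si](C(C)C)(C(C)C)C(C)C | intermediate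
11 | (4S,5S)-4-methyl-4-(4-methylpent-3-en-1-yl)-1-(triisopropylsilyloxy)-5-[(triisopropylsilyl)ethynyl]cyclohex-1-ene | C1C(O[Si](C(C)C)(C(C)C)C(C)C)=CC[C@](C)(CCC=C(C)C)[C@H]1C#C[Si](C(C)C)(C(C)C)C(C)C | intermediate
12 | (4S,5S)-4-methyl-4-(4-methylpent-3-en-1-yl)-5-[(triisopropylsilyl)ethynyl]cyclohex-2-en-1-one | C1C(=O)C=C[C@](C)(CCC=C(C)C)[C@H]1C#C[Si](C(C)C)(C(C)C)C(C)C | intermediate
13 | allyl bromide | C=CCBr | starting material
14 | lithium dienolate of 12 (O–Li on C1, C1=C6) | C1=C(O[Li])C=C[C@](C)(CCC=C(C)C)[C@H]1C#C[Si](C(C)C)(C(C)C)C(C)C | intermediate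
15 | (4S,5S,6S)-4-methyl-4-(4-methylpent-3-en-1-yl)-6-(prop-2-en-1-yl)-5-[(triisopropylsilyl)ethynyl]cyclohex-2-en-1-one | C=CC[C@@H]1C(=O)C=C[C@](C)(CCC=C(C)C)[C@H]1C#C[Si](C(C)C)(C(C)C)C(C)C | intermediate
16 | formaldehyde | C=O | starting material
17 | lithium dienolate of 15 (O–Li on C1, C1=C6) | C=CCC1=C(O[Li])C=C[C@](C)(CCC=C(C)C)[C@H]1C#C[Si](C(C)C)(C(C)C)C(C)C | intermediate
18 | (4S,5R,6R)-6-(hydroxymethyl)-4-methyl-4-(4-methylpent-3-en-1-yl)-6-(prop-2-en-1-yl)-5-[(triisopropylsilyl)ethynyl]cyclohex-2-en-1-one | OC[C@]1(CC=C)C(=O)C=C[C@](C)(CCC=C(C)C)[C@H]1C#C[Si](C(C)C)(C(C)C)C(C)C | intermediate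
19 | (4S,5S,6S)-6-(bromomethyl)-4-methyl-4-(4-methylpent-3-en-1-yl)-6-(prop-2-en-1-yl)-5-[(triisopropylsilyl)ethynyl]cyclohex-2-en-1-one | BrC[C@]1(CC=C)C(=O)C=C[C@](C)(CCC=C(C)C)[C@H]1C#C[Si](C(C)C)(C(C)C)C(C)C | intermediate
20 | (4S,5S,6S)-4-methyl-4-(4-methylpent-3-en-1-yl)-6-(prop-2-en-1-yl)-5-[(triisopropylsilyl)ethynyl]cyclohept-2-en-1-one | C=CC[C@H]1CC(=O)C=C[C@](C)(CCC=C(C)C)[C@H]1C#C[Si](C(C)C)(C(C)C)C(C)C | intermediate
21 | (4S,5S,6S)-4-methyl-4-(4-methylpent-3-en-1-yl)-6-(2-oxopropyl)-5-[(triisopropylsilyl)ethynyl]cyclohept-2-en-1-one | CC(=O)C[C@H]1CC(=O)C=C[C@](C)(CCC=C(C)C)[C@H]1C#C[Si](C(C)C)(C(C)C)C(C)C | intermediate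
22 | (4R,5S,6S)-2-iodo-4-methyl-4-(4-methylpent-3-en-1-yl)-6-(2-oxopropyl)-5-[(triisopropylsilyl)ethynyl]cyclohept-2-en-1-one | CC(=O)C[C@H]1CC(=O)C(I)=C[C@](C)(CCC=C(C)C)[C@H]1C#C[Si](C(C)C)(C(C)C)C(C)C | intermediate
23 | (tributylstannyl)methanol | CCCC[Sn](CO)(CCCC)CCCC | starting material
24 | (4S,5S,6S)-2-(hydroxymethyl)-4-methyl-4-(4-methylpent-3-en-1-yl)-6-(2-oxopropyl)-5-[(triisopropylsilyl)ethynyl]cyclohept-2-en-1-one | CC(=O)C[C@H]1CC(=O)C(CO)=C[C@](C)(CCC=C(C)C)[C@H]1C#C[Si](C(C)C)(C(C)C)C(C)C | intermediate
25 | (4S,5R,6S)-5-ethynyl-2-(hydroxymethyl)-4-methyl-4-(4-methylpent-3-en-1-yl)-6-(2-oxopropyl)cyclohept-2-en-1-one | CC(=O)C[C@H]1CC(=O)C(CO)=C[C@](C)(CCC=C(C)C)[C@H]1C#C | intermediate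
26 | 3-methylbut-2-enoic acid | CC(C)=CC(=O)O | starting material
27 | (Z)-2-[(4R,5R,6S)-2-(hydroxymethyl)-4-methyl-4-(4-methylpent-3-en-1-yl)-1-oxo-6-(2-oxopropyl)cyclohept-2-en-5-yl]ethenyl 3-methylbut-2-enoate | CC(=O)C[C@H]1CC(=O)C(CO)=C[C@](C)(CCC=C(C)C)[C@H]1/C=C\OC(=O)C=C(C)C | target

Total step count: 15. Longest linear sequence: 14 steps (steps 1 and 3 to 15; step 2 is a side branch).

Steps most likely to fail

Step 10. The primary radical may take hydrogen from the tin hydride before it has added to the conjugated C1 carbonyl, which would leave C7 as a methyl group on an unexpanded ring. The C6 radical may also abstract an allylic hydrogen from the homoprenyl chain, and the slim alkyne may discriminate the two faces of C6 incompletely. The fallback sets out from 15 and returns at 20; it forms the C1–C7 bond without a primary radical. Enone 15 is deprotonated at C6 (LiN(iPr)2) and silylated with Me3SiCl to give the trimethylsilyl dienol ether F1. Cyclopropanation of its electron-rich enol ether double bond with Et2Zn/CH2I2 gives the siloxycyclopropane F2. FeCl3 in DMF then opens the internal cyclopropane bond oxidatively, the known ring enlargement of siloxycyclopropanes, to give the tertiary β-chloro cycloheptenone F3. Bu3SnH/AIBN removes the chlorine through the same C6 radical and should give 20. Because nothing has to be outrun any more, the donor can be used in excess and at lower temperature, which also shortens the lifetime of the C6 radical.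

Step 3. The trisubstituted dienophile may react too slowly with the moderately reactive siloxydiene at the temperature needed for induction, or the catalyst may differentiate the enal faces poorly. The fallback sets out from 3 and 5 and returns at 6; it replaces induction by resolution. Cycloaddition promoted by Me2AlCl (CH2Cl2, −78 °C) gives racemic material, that is 6 together with its enantiomer F4; the cis CH3/alkynyl relationship does not depend on the promoter. Condensation with (1R,2R)-N,N'-dimethyl-1,2-diphenylethane-1,2-diamine (molecular sieves, Et2O) converts the two aldehydes into the diastereomeric imidazolidine F5 (from 6) and imidazolidine F6 (from F4), which are separated by chromatography. Brief two-phase treatment of F5 with dilute aqueous acid returns 6 and the diamine.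

Step 15. Vinylidene formation at the hindered alkyne (a secondary carbon next to a quaternary one) may be slow, so that Markovnikov addition, alkyne oligomerisation or isomerisation of the allylic alcohol compete. The fallback sets out from 25 and returns at 27; it makes the C–O bond by copper catalysis on a preformed Z-alkenyl iodide. The alkyne terminus of 25 is iodinated (N-iodosuccinimide, AgNO3 cat., acetone) to the iodoalkyne F7. Diimide, generated from 2-nitrobenzenesulfonyl hydrazide and Et3N, reduces it to the (Z)-alkenyl iodide F8. Copper-catalysed coupling with 26 (CuI, 1,10-phenanthroline, Cs2CO3, toluene, 80 °C) should form the enol ester with retention of the Z geometry and give 27.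

Further compounds
F1 | step 10 | trimethylsilyl dienol ether of 15 (O–SiMe3 on C1, C1=C6, C2=C3) | C=CCC1=C(O[Si](C)(C)C)C=C[C@](C)(CCC=C(C)C)[C@H]1C#C[Si](C(C)C)(C(C)C)C(C)C
F2 | step 10 | siloxycyclopropane from F1 (CH2 bridging C1 and C6; configuration at C1 and C6 left open, both centres are lost in the next operation) | C=CCC12CC1(O[Si](C)(C)C)C=C[C@](C)(CCC=C(C)C)[C@H]2C#C[Si](C(C)C)(C(C)C)C(C)C
F3 | step 10 | (4S,5S)-6-chloro-4-methyl-4-(4-methylpent-3-en-1-yl)-6-(prop-2-en-1-yl)-5-[(triisopropylsilyl)ethynyl]cyclohept-2-en-1-one (C6 epimers) | C=CCC1(Cl)CC(=O)C=C[C@](C)(CCC=C(C)C)[C@H]1C#C[Si](C(C)C)(C(C)C)C(C)C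
F4 | step 3 | (4R,5R)-4-methyl-1-(triisopropylsilyloxy)-5-[(triisopropylsilyl)ethynyl]cyclohex-1-ene-4-carbaldehyde (enantiomer of 6) | C1C(O[Si](C(C)C)(C(C)C)C(C)C)=CC[C@@](C)(C=O)[C@@H]1C#C[Si](C(C)C)(C(C)C)C(C)C
F5 | step 3 | (4R,5R)-1,3-dimethyl-4,5-diphenylimidazolidine formed at the aldehyde carbon of 6 | C1C(O[Si](C(C)C)(C(C)C)C(C)C)=CC[C@](C)(C2N(C)[C@H](c3ccccc3)[C@@H](c3ccccc3)N2C)[C@H]1C#C[Si](C(C)C)(C(C)C)C(C)C
F6 | step 3 | (4R,5R)-1,3-dimethyl-4,5-diphenylimidazolidine formed at the aldehyde carbon of F4 | C1C(O[Si](C(C)C)(C(C)C)C(C)C)=CC[C@@](C)(C2N(C)[C@H](c3ccccc3)[C@@H](c3ccccc3)N2C)[C@@H]1C#C[Si](C(C)C)(C(C)C)C(C)C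
F7 | step 15 | 5-(iodoethynyl) analogue of 25 | CC(=O)C[C@H]1CC(=O)C(CO)=C[C@](C)(CCC=C(C)C)[C@H]1C#CI
F8 | step 15 | 5-[(Z)-2-iodoethenyl] analogue of 25 | CC(=O)C[C@H]1CC(=O)C(CO)=C[C@](C)(CCC=C(C)C)[C@H]1/C=C\I
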